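**Retrosynthetic overview**
1. The last bond made is the benzylic C–O bond of the dibenzyl ether, from the ring-B p-hydroxybenzyl bromide 8 and the ring-A benzyl alcohol 12.
2. Ring B is hexasubstituted (C1 CH2O, C2 Br, C3 O, C4 O, C5 Br, C6 Br). Its C2–C3–C4–C5 edge (Br, O, O, Br) is mirror-symmetric and maps onto the four ring carbons of 2,5-dibromo-3,4-dimethoxythiophene 1,1-dioxide 3; C1 (CH2O) and C6 (Br) map onto the bromoalkyne 5.
3. Key disconnection: the C1–C2 and C5–C6 bonds of ring B, formed by [4+2] cycloaddition of 3 with 5 and loss of SO2 to give arene 7.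
4. Ring A is not constructed: it is isovanillin, dibrominated at C2 and C6, demethylated and reduced to 12.
5. Order of ring formation: ring B (step 4) is the only ring built; ring A is bought as an arene.

Key step: step 4

Remark: the target has no stereocentre or other stereogenic element, so it is achiral and the request for a single enantiomer is met by the constitution alone.
Assumption: prop-2-ynyl acetate (4) is purchased as such, and HOF·MeCN is prepared just before use from dilute F2/N2 and aqueous acetonitrile.

**Step 1**
Reactants: 1 3,4-dimethoxythiophene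
Product: 2 2,5-dibromo-3,4-dimethoxythiophene
Conditions: NBS (2.05 equiv), CHCl3/AcOH, 0 °C, dark
Reagents that add atoms: N-bromosuccinimide, O=C1CCC(=O)N1Br
Why: Electrophilic aromatic bromination should take place at the two free α-positions of the electron-rich 3,4-dialkoxythiophene, which are the only open ring positions and are activated by both sulfur and the adjacent methoxy groups.

**Step 2**
Reactants: 2 2,5-dibromo-3,4-dimethoxythiophene
Product: 3 2,5-dibromo-3,4-dimethoxythiophene 1,1-dioxide
Conditions: HOF·MeCN (2.5 equiv, from 10% F2/N2 and MeCN/H2O), CH2Cl2, 0 °C, 15 min; then aq. NaHCO3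
Reagents that add atoms: hypofluorous acid–acetonitrile complex, OF.CC#N
Why: S-oxidation of a thiophene to its 1,1-dioxide by electrophilic oxygen transfer from HOF·MeCN is established for 2,5-dihalothiophenes, and here the short contact time with bicarbonate quench should spare the C=C–OMe units while full substitution keeps the dioxide from dimerising.

**Step 3**
Reactants: 4 prop-2-ynyl acetate
Product: 5 3-bromoprop-2-ynyl acetate
Conditions: NBS (1.1 equiv), AgNO3 (10 mol %), acetone, rt; filtration through silica, distillation
Reagents that add atoms: N-bromosuccinimide, O=C1CCC(=O)N1Br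
Why: Silver-catalysed bromination of a terminal alkyne with NBS (through the silver acetylide) should give the 1-bromoalkyne without touching the ester.

**Step 4**
Reactants: 3 2,5-dibromo-3,4-dimethoxythiophene 1,1-dioxide; 5 3-bromoprop-2-ynyl acetate
Product: 7 (2,5,6-tribromo-3,4-dimethoxyphenyl)methyl acetate, via thiabicycloheptadiene dioxide adduct 6 (not isolated)
Conditions: 5 (4 equiv), BHT (cat.), PhCl, 130 °C, sealed tube, Ar
Reagents that add atoms: none
Why: The non-aromatic cyclic diene 3 should add through C2 and C5 across the C≡C bond of 5 in a thermal [4+2] cycloaddition to give the 7-thiabicyclo[2.2.1]hepta-2,5-diene 7,7-dioxide 6, whose SO2 bridge leaves at once by retro-cheletropic extrusion, the gain of aromaticity making the sequence irreversible. The closest known reaction type is the benzannulation of halogenated thiophene 1,1-dioxides with alkynes (Diels–Alder reaction followed by SO2 loss) used to make polyhalobenzenes. Ring B is thereby closed as a six-membered carbocycle by intermolecular [4+2] formation of its C1–C2 and C5–C6 bonds, the sulfonyl bridge serving as a traceless link between the diene termini. The two bridgehead stereocentres of 6 are fixed relative to each other by the bicycle, form as a racemate and are erased on aromatisation, so no stereocontrol is required. No regiocontrol is needed either, because the diene has a mirror plane through sulfur and both orientations of the unsymmetrical alkyne lead to the same arene. The selectivity that matters is cross-cycloaddition over self-dimerisation or decomposition of the diene, which the full substitution of all four diene carbons and the excess of 5 should secure, while the lower electrophilicity caused by the two methoxy donors is answered by the high temperature.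

**Step 5**
Reactants: 7 (2,5,6-tribromo-3,4-dimethoxyphenyl)methyl acetate
Product: 8 3,4,6-tribromo-5-(bromomethyl)benzene-1,2-diol (2,5,6-tribromo-3,4-dihydroxybenzyl bromide)
Conditions: BBr3 (5 equiv), CH2Cl2, −78 °C to rt; cold water quench (no alcohol), EtOAc extraction, used crude
Reagents that add atoms: boron tribromide, BrB(Br)Br
Why: BBr3 ether cleavage should remove both aryl methyl groups while the same reagent converts the boron-activated benzylic acetate into the benzylic bromide by C–O cleavage, the aryl C–Br bonds being inert and the alcohol-free cold quench preserving the p-hydroxybenzyl bromide.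

**Step 6**
Reactants: 9 isovanillin (3-hydroxy-4-methoxybenzaldehyde)
Product: 10 2,6-dibromo-3-hydroxy-4-methoxybenzaldehyde
Conditions: Br2 (2.3 equiv), NaOAc (2.5 equiv), AcOH, rt to 50 °C
Reagents that add atoms: bromine, BrBr
Why: Electrophilic aromatic bromination is directed by the free C3 hydroxyl to its ortho (C2) and para (C6) positions, whereas C5 is activated only by the weaker methoxy donor and should remain unsubstituted.

**Step 7**
Reactants: 10 2,6-dibromo-3-hydroxy-4-methoxybenzaldehyde
Product: 11 2,6-dibromo-3,4-dihydroxybenzaldehyde
Conditions: BBr3 (3 equiv), CH2Cl2, −78 °C to rt; H2O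
Reagents that add atoms: none
Why: BBr3 demethylation of an aryl methyl ether is assisted here by the neighbouring phenol, which binds boron next to the methoxy group, and the aldehyde is recovered on hydrolytic work-up.

**Step 8**
Reactants: 11 2,6-dibromo-3,4-dihydroxybenzaldehyde
Product: 12 3,5-dibromo-4-(hydroxymethyl)benzene-1,2-diol (2,6-dibromo-3,4-dihydroxybenzyl alcohol)
Conditions: NaBH4 (2 equiv), THF/H2O, 0 °C to rt; aq. NH4Cl to pH 6, EtOAc
Reagents that add atoms: none
Why: Borohydride reduction of the aryl aldehyde to the benzyl alcohol leaves aryl bromides and the catechol untouched, and the near-neutral, alcohol-free work-up should avoid solvolysis of the p-hydroxybenzyl alcohol.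

**Step 9**
Reactants: 8 3,4,6-tribromo-5-(bromomethyl)benzene-1,2-diol; 12 3,5-dibromo-4-(hydroxymethyl)benzene-1,2-diol
Product: 13 3,4,6-tribromo-5-{[(2,6-dibromo-3,4-dihydroxyphenyl)methoxy]methyl}benzene-1,2-diol (target)
Conditions: 12 (3 equiv), 2,6-di-tert-butyl-4-methylpyridine (1.2 equiv), 4 Å MS, dry MeCN, 40 °C, Ar, dark; excess 12 recovered by chromatography
Reagents that add atoms: none
Why: SN1-type solvolytic etherification of the p-hydroxybenzyl bromide through its para-hydroxyl-stabilised benzylic cation (O-protonated p-quinone methide) should be trapped by the primary benzylic hydroxyl of 12, the most nucleophilic neutral oxygen present, while the hindered pyridine removes HBr without deprotonating the bromocatechols and the excess of 12 suppresses self-condensation of 8.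

**Compound list**
1 | 3,4-dimethoxythiophene | COc1cscc1OC | starting material
2 | 2,5-dibromo-3,4-dimethoxythiophene | COc1c(Br)sc(Br)c1OC | intermediate
3 | 2,5-dibromo-3,4-dimethoxythiophene 1,1-dioxide | COC1=C(Br)S(=O)(=O)C(Br)=C1OC | intermediate
4 | prop-2-ynyl acetate | CC(=O)OCC#C | starting material
5 | 3-bromoprop-2-ynyl acetate | CC(=O)OCC#CBr | intermediate
6 | (1,3,4-tribromo-5,6-dimethoxy-7,7-dioxo-7λ6-thiabicyclo[2.2.1]hepta-2,5-dien-2-yl)methyl acetate (racemic, one enantiomer written; not isolated) | CC(=O)OCC1=C(Br)[C@@]2(Br)C(OC)=C(OC)[C@]1(Br)S2(=O)=O | intermediate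
7 | (2,5,6-tribromo-3,4-dimethoxyphenyl)methyl acetate | CC(=O)OCc1c(Br)c(OC)c(OC)c(Br)c1Br | intermediate
8 | 3,4,6-tribromo-5-(bromomethyl)benzene-1,2-diol | BrCc1c(Br)c(O)c(O)c(Br)c1Br | intermediate
9 | isovanillin (3-hydroxy-4-methoxybenzaldehyde) | COc1ccc(C=O)cc1O | starting material
10 | 2,6-dibromo-3-hydroxy-4-methoxybenzaldehyde | COc1cc(Br)c(C=O)c(Br)c1O | intermediate
11 | 2,6-dibromo-3,4-dihydroxybenzaldehyde | O=Cc1c(Br)cc(O)c(O)c1Br | intermediate
12 | 3,5-dibromo-4-(hydroxymethyl)benzene-1,2-diol | OCc1c(Br)cc(O)c(O)c1Br | intermediate
13 | 3,4,6-tribromo-5-{[(2,6-dibromo-3,4-dihydroxyphenyl)methoxy]methyl}benzene-1,2-diol | Oc1cc(Br)c(COCc2c(Br)c(O)c(O)c(Br)c2Br)c(Br)c1O | target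

**Step count**
Total steps: 9. Longest linear sequence: 5 steps (steps 1, 2, 4, 5, 9).

**Steps most likely to fail**

Step 4. The cycloaddition may be outrun by thermal decomposition of the bromoalkyne or of the enol-ether sulfone, because the methoxy donors lower the electrophilicity of the diene and force a high temperature. Fallback: ring B is then made by electrophilic substitution on an existing arene instead of by benzannulation. It sets out from 11: bromination (Br2, AcOH, rt) at the only free ring carbon, C5, ortho to the C4 hydroxyl, should give 2,5,6-tribromo-3,4-dihydroxybenzaldehyde F1. Reduction (NaBH4, THF/H2O, 0 °C, near-neutral work-up) should give 3,4,6-tribromo-5-(hydroxymethyl)benzene-1,2-diol F2. Treatment with HBr (33% in AcOH, CH2Cl2, rt) should convert this p-hydroxybenzyl alcohol into the bromide, which is compound 8, where the route is rejoined.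

Step 2. Oxygen transfer may go to the electron-rich C=C–OMe units, or the HF formed may hydrolyse the enol-ether sulfone, instead of clean oxidation at sulfur. Fallback: oxidation is carried out on a silylated thiophene and the bromines are introduced afterwards. It sets out from 1: double α-lithiation (n-BuLi 2.2 equiv, TMEDA, THF, −78 to 0 °C) and TMSCl quench should give 3,4-dimethoxy-2,5-bis(trimethylsilyl)thiophene F3. The silyl groups make sulfur more nucleophilic and shield the diene, so that mCPBA (CH2Cl2, NaHCO3, rt) should suffice to reach 3,4-dimethoxy-2,5-bis(trimethylsilyl)thiophene 1,1-dioxide F4. Ipso-bromodesilylation (Br2, AgBF4, CH2Cl2, 0 °C) at the two enol-ether β-carbons should then give 3, where the route is rejoined.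

Step 9. Both partners are p-hydroxybenzyl systems, so ionisation on either side may exchange the product into the two symmetrical ethers, a catechol oxygen may be alkylated, and the quinone methide may oligomerise. Fallback: the ether is formed with the phenols masked as acetates, which cannot ionise through a quinone methide. It sets out from 8 and 11. Acid-catalysed acetylation of 8 (Ac2O, cat. H2SO4, 0 °C) should give 3,4,6-tribromo-5-(bromomethyl)-1,2-phenylene diacetate F5. Acetylation of 11 (Ac2O, pyridine) should give 3,5-dibromo-4-formyl-1,2-phenylene diacetate F6, and chemoselective aldehyde reduction (BH3·SMe2, THF, 0 °C) should give 3,5-dibromo-4-(hydroxymethyl)-1,2-phenylene diacetate F7. Silver-promoted etherification of F5 with F7 (AgOTf, 2,6-di-tert-butylpyridine, CH2Cl2, 0 °C to rt) should give the tetraacetate of the target F8. Mild methanolysis of the aryl acetates (cat. K2CO3, MeOH, 0 °C, then AcOH) should then release 13, the end of the route.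

**Further compounds**
F1 | step 4 | 2,5,6-tribromo-3,4-dihydroxybenzaldehyde | O=Cc1c(Br)c(O)c(O)c(Br)c1Br
F2 | step 4 | 3,4,6-tribromo-5-(hydroxymethyl)benzene-1,2-diol | OCc1c(Br)c(O)c(O)c(Br)c1Br
F3 | step 2 | 3,4-dimethoxy-2,5-bis(trimethylsilyl)thiophene | COc1c([Si](C)(C)C)sc([Si](C)(C)C)c1OC
F4 | step 2 | 3,4-dimethoxy-2,5-bis(trimethylsilyl)thiophene 1,1-dioxide | COC1=C([Si](C)(C)C)S(=O)(=O)C([Si](C)(C)C)=C1OC
F5 | step 9 | 3,4,6-tribromo-5-(bromomethyl)-1,2-phenylene diacetate | CC(=O)Oc1c(Br)c(CBr)c(Br)c(Br)c1OC(C)=O
F6 | step 9 | 3,5-dibromo-4-formyl-1,2-phenylene diacetate | CC(=O)Oc1cc(Br)c(C=O)c(Br)c1OC(C)=O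
F7 | step 9 | 3,5-dibromo-4-(hydroxymethyl)-1,2-phenylene diacetate | CC(=O)Oc1cc(Br)c(CO)c(Br)c1OC(C)=O
F8 | step 9 | tetraacetate of the target (bis-catechol tetraacetate of 13) | CC(=O)Oc1cc(Br)c(COCc2c(Br)c(OC(C)=O)c(OC(C)=O)c(Br)c2Br)c(Br)c1OC(C)=O
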